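## The problem

Target 17 is a 2,3-dihydrobenzofuran: ring A is the benzo ring (C3a, C4–C7, C7a) and ring B the oxygen heterocycle (O1, C2, C3, C3a, C7a). It carries an (E)-acrylic acid at C5, para to O1. At C2 it carries the side chain C1'(H)(CH3)–C2'H2–O, whose oxygen is acylated by (E)-4-hydroxycinnamic acid.

There are two adjacent stereocentres, C2 (S, in ring B) and C1' (S, exocyclic). With the chain C3–C2–C1'–C2' drawn in zigzag, the oxygen on C2 and the methyl on C1' lie on the same side, so the array is that of a syn 2-methyl-1,3-diol. C2 is a carbinol carbon and can be set by asymmetric ketone reduction. C1' bears only H, CH3 and two carbon substituents, so it must come from the chiral pool or be set by relay from C2.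

The two cinnamoyl alkenes, the free phenol, the free acid and the one alkyl ester that must outlive liberation of that acid rule out hydride, strong base and hydrolysis late in the route. These groups should therefore arrive last and the final unmasking should be acidic. The acrylate sits para to O1, so C5 can be functionalised by electrophilic substitution once ring B exists.

The feature that enables the key step is that O1 and the oxygen on C2' are 1,3-related across C1'. Before ring B is closed, O1 is a free hydroxyl on C2 next to an isopropenyl group (C1'=C2'). A silicon atom on that oxygen can reach C2' through a five-membered O–Si–C2'–C1'–C2 ring, and in doing so it delivers hydrogen to C1' under the control of C2.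

## Retrosynthesis

**17 ⇒ 16.** The O–C(CH3)3 bond of a tert-butyl ester is cut. Acidolysis is the one unmasking that leaves the primary coumarate ester, both alkenes and the phenol alone, so the C5 acid is carried as its tert-butyl ester 16.

**16 ⇒ 14 + 15.** The C2'–O bond of the coumarate is cut, not the acyl–O bond. Acylation of alcohol 14 would require a protected coumaric acid, because the free phenol competes. A Mitsunobu reaction instead uses unprotected (E)-4-hydroxycinnamic acid 15 as the pronucleophile, since only the carboxylic acid is acidic enough to be alkylated. The forward step must be chemoselective for carboxylate over phenoxide; no stereocentre is involved, because C2' is a CH2.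

**14 ⇒ 12 + 13.** The C5–vinyl bond is cut. A Mizoroki–Heck reaction of aryl bromide 12 with tert-butyl acrylate 13 gives the E alkene directly and tolerates the free primary alcohol. This removes three carbons and the only conjugated system on the core.

**12 ⇒ 11.** The C5–Br bond is cut. O1 directs bromination to its para position, so the halogen need not be carried through the early steps, where two different halides would have to be distinguished.

**11 ⇒ 10.** The O1–C7a bond is cut. Closing ring B at the aryl carbon leaves the C2–O bond untouched from the moment it is made, so the configuration at C2 is retained. The neighbouring cut, O1–C2 by displacement at C2, would invert that centre and invite elimination. Precursor 10 is an acyclic syn diol with an ortho bromide. The forward step must let the secondary hydroxyl (five-membered closure) win over the primary one (seven-membered closure).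

**10 ⇒ 9 ⇒ 8.** The C2'–O bond of 10 is traced back to a C2'–Si bond in oxasilolane 9. Then the C2'–Si and C1'–H bonds are cut to give hydrosilyl ether 8. An intermolecular hydroboration of the same alkene would be biased towards the anti isomer and would leave regiochemistry and facial control to the reagent. The tether fixes regiochemistry by ring size, delivers hydrogen from the oxygen-bearing face, and leaves silicon as a masked hydroxyl. Precursor 8 has one stereocentre and no ring beyond the arene. The forward reaction must provide diastereoface selectivity at C1'.

**8 ⇒ 6 + 7.** The Si–O bond is cut. Allylic alcohol 6 is silylated with 1,1,3,3-tetramethyldisilazane 7, which releases only ammonia and leaves no salts to poison platinum.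

**6 ⇒ 5.** The C2–H bond is cut. Enone 5 is achiral, and its two carbonyl substituents (branched alkenyl against CH2Ar) are of the kind an oxazaborolidine catalyst distinguishes. Enantioselective addition of an isopropenyl nucleophile to an enolisable arylacetaldehyde would be the less dependable alternative.

**5 ⇒ 3 + 4; 3 ⇒ 1.** The C2–C1' bond is cut. Isopropenylmagnesium bromide 4 adds once to Weinreb amide 3, made from 2-(2-bromophenyl)acetic acid 1 through acyl imidazole 2. All skeleton carbons then come from 1, 4, 13 and 15.

## Roads not taken

**Alternative 1:** The C2–C1' and C3–C3a bonds are cut together.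

- **Forward step.** Secondary boronate A1 and vinyllithium A2 form a vinyl ate complex. This undergoes conjunctive cross-coupling with 2-chlorophenyl triflate A3 under Pd(OAc)2 and the ferrocenyl diphosphine MandyPhos. C1' migrates from boron to C2 while the aryl group bonds to C3, giving boronate A4. C–B oxidation and ring closure through the chloride would follow.
- **Merits.** The route is convergent. C2 is set by the ligand, independently of C1', which arrives already resolved.
- **Weak points.** An α-branched secondary alkyl group is the least willing migrating group in this 1,2-shift. A1 has a silyloxy group β to boron, and four-coordinate boronates of that type can fragment by β-elimination. The pairing of ligand with the C1' centre is untested. A1 needs its own asymmetric synthesis. Ring closure would then depend on an aryl chloride.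
- **Comparison.** On convergence and on independent control of the two centres this road is better. The chosen plan offers commodity starting materials and a tether reaction for which this substitution pattern is the standard case.

**Alternative 2:** The C2–C3 bond is cut.

- **Forward step.** Aryldiazoacetate A5 loses N2 with Rh2(R-PTTL)4, and the rhodium carbene inserts into a C–H bond of the O–CH2 group. This closes ring B and gives cis ester A6.
- **Merits.** C1' comes from the chiral pool and needs no induction. The C5 bromine is present from the start. Ring B and C2 are formed in one step.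
- **Weak points.** The C3 ester is not in the target. Its removal needs reductive cleavage of the trichloroethyl group and a radical decarboxylation, which builds and destroys a stereocentre. The reacting C–H is on an unactivated alkyl ether carbon, a poorer substrate than the benzylic ethers for which this insertion is best established. The C1' methine offers a competing six-membered insertion. A diazo compound must be made and handled.
- **Comparison.** This road is superior in the certainty of C1' and saves the bromination. The chosen plan has no superfluous carbon to excise and no diazo intermediate.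

**Alternative 3:** The O1–C2 and C3–C3a bonds are cut at once.

- **Forward step.** 4-Bromo-2-iodophenol A7 and isoprene A8 combine under Pd2(dba)3 and a chiral phosphine. The aryl group adds to the unsubstituted vinyl terminus and the phenoxide closes onto the π-allyl, giving isopropenyl dihydrobenzofuran A9.
- **Merits.** Ring B, C2 and the C5 halogen come from two commodity chemicals in one step. Hydroboration, Heck reaction, esterification and deprotection would finish the synthesis in roughly half the steps of the chosen plan.
- **Weak points.** C1' would have to be set by hydroboration of an alkene whose neighbouring oxygen is already arylated, so no tether is possible. Uncatalysed hydroboration of 2-substituted allylic ethers is biased towards the anti array, the opposite of what 17 needs. Chiral boranes discriminate 1,1-disubstituted alkenes poorly. Regio- and enantiocontrol of the annulation with so simple a diene are also uncertain.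
- **Comparison.** This road is clearly better in step economy. The chosen plan accepts about twice the length in exchange for a controlled C1', the one centre the short route cannot reach.

Key step: step 5

Assumption: hydrosilyl ether 8 and oxasilolane 9 are moisture-sensitive and are carried forward as crude concentrates without chromatography; each is still a discrete compound of the route.

## Route

**Step 1**
Reactants: 1 2-(2-bromophenyl)acetic acid
Product: 3 2-(2-bromophenyl)-N-methoxy-N-methylacetamide, via 1-[(2-bromophenyl)acetyl]imidazole 2 (not isolated)
Conditions: CDI (1.1 equiv), CH2Cl2, rt; then MeNH(OMe)·HCl (1.3 equiv), rt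
Reagents that add atoms: N,O-dimethylhydroxylamine hydrochloride, CNOC.Cl; 1,1'-carbonyldiimidazole, O=C(n1ccnc1)n1ccnc1 (its imidazolyl group appears only in intermediate 2)
Why: Amide formation through an acyl imidazole; the hydrochloride protonates the departing imidazole, so no further base is needed and the aryl bromide is untouched.

**Step 2**
Reactants: 3 2-(2-bromophenyl)-N-methoxy-N-methylacetamide; 4 isopropenylmagnesium bromide
Product: 5 1-(2-bromophenyl)-3-methylbut-3-en-2-one
Conditions: 4 (1.4 equiv, THF), THF, −20 → 0 °C; poured into cold 1 M HCl
Reagents that add atoms: none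
Why: Weinreb ketone synthesis; the magnesium chelate of the tetrahedral adduct persists until the quench, so a second addition cannot occur, and the acidic inverse quench protonates the released amine before it can add to the enone.

**Step 3**
Reactants: 5 1-(2-bromophenyl)-3-methylbut-3-en-2-one
Product: 6 (2S)-1-(2-bromophenyl)-3-methylbut-3-en-2-ol
Conditions: (R)-2-methyl-CBS-oxazaborolidine [(3aR)-1-methyl-3,3-diphenyltetrahydro-1H,3H-pyrrolo[1,2-c][1,3,2]oxazaborole] (0.15 equiv), catecholborane (1.8 equiv), toluene, −78 °C; MeOH, then aq. NaOH wash
Reagents that add atoms: none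
Why: Corey–Bakshi–Shibata reduction; the branched alkenyl group acts as the large substituent and CH2Ar as the small one, so the (R)-catalyst delivers hydride to the face that gives the (S)-alcohol, and catecholborane at low temperature leaves the 1,1-disubstituted alkene and the conjugate position alone.

**Step 4**
Reactants: 6 (2S)-1-(2-bromophenyl)-3-methylbut-3-en-2-ol; 7 1,1,3,3-tetramethyldisilazane
Product: 8 {[(2S)-1-(2-bromophenyl)-3-methylbut-3-en-2-yl]oxy}dimethylsilane
Conditions: 7 (1.0 equiv), neat, rt → 60 °C, N2 sweep; volatiles removed in vacuo
Reagents that add atoms: none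
Why: O-silylation of an alcohol by a disilazane with loss of ammonia; the C2–O bond is not touched, so the configuration is kept, and no amine salt remains to inhibit the platinum catalyst of the next step.

**Step 5**
Reactants: 8 {[(2S)-1-(2-bromophenyl)-3-methylbut-3-en-2-yl]oxy}dimethylsilane
Product: 9 (4R,5S)-5-[(2-bromophenyl)methyl]-2,2,4-trimethyl-1,2-oxasilolane (cis)
Conditions: Pt2[(CH2=CHSiMe2)2O]3 (Karstedt catalyst, 0.5 mol % Pt), hexane (0.1 M), rt → 60 °C
Reagents that add atoms: none
Why: Zerovalent platinum inserts into the Si–H bond of 8, the tethered alkene inserts into Pt–H with hydrogen going to the internal carbon C1' and platinum to the terminal carbon C2', and reductive elimination forms the C2'–Si bond (Chalk–Harrod cycle). The closest known reaction type is this very one, the platinum-catalysed intramolecular hydrosilylation of hydrodimethylsilyl ethers of 2-substituted allylic alcohols, the established entry to syn 2-methyl-1,3-diols after oxidation. One ring closes, the 1,2-oxasilolane, in the 5-endo mode; the exo alternative would be a four-membered ring, so the two-atom O–Si tether forces silicon onto C2' and hydrogen onto C1'. The new stereocentre C1' (C4 of 9) is controlled by the C2 stereocentre from step 3 (C5 of 9). For the Si–Pt–H unit to reach a π face the C2–O bond must stand roughly perpendicular to the alkene plane, and of the two rotamers that allow this, the one with the carbinol hydrogen beside the vinylic methyl and the 2-bromobenzyl group over the =CH2 terminus avoids A(1,2) strain. Hydrogen is then delivered to the alkene face on which the oxygen sits, which places CH3 and CH2Ar cis on the ring and gives (4R,5S)-9 from (S)-8. The step therefore needs only diastereoface selectivity, secured by the size difference between H and CH2Ar on C2; regiochemistry is fixed by the tether, intermolecular addition is disfavoured by dilution, and the aryl bromide is inert to zerovalent platinum at this temperature. Any trans isomer is carried to diol 10 and removed there by chromatography.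

**Step 6**
Reactants: 9 (4R,5S)-5-[(2-bromophenyl)methyl]-2,2,4-trimethyl-1,2-oxasilolane
Product: 10 (2S,3S)-4-(2-bromophenyl)-2-methylbutane-1,3-diol
Conditions: 30% aq. H2O2, KF, KHCO3, THF/MeOH (1:1), rt → 40 °C; aq. Na2S2O3
Reagents that add atoms: hydrogen peroxide, OO
Why: Tamao–Fleming oxidation of an alkoxysilane; fluoride-activated silicon accepts hydroperoxide and the C2' carbon migrates to oxygen with retention, while the Si–O bond to C2 is hydrolysed, so the cis ring becomes the syn diol with both stereocentres unchanged.

**Step 7**
Reactants: 10 (2S,3S)-4-(2-bromophenyl)-2-methylbutane-1,3-diol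
Product: 11 (2S)-2-[(2S)-2,3-dihydro-1-benzofuran-2-yl]propan-1-ol
Conditions: CuI (10 mol %), 3,4,7,8-tetramethyl-1,10-phenanthroline (20 mol %), Cs2CO3 (2.0 equiv), toluene, 110 °C
Reagents that add atoms: none
Why: Ullmann-type intramolecular C–O coupling under monovalent copper; the secondary alkoxide closes the five-membered ring far faster than the primary one could close a seven-membered ring, and because only the aryl C–Br bond is broken the C2 configuration is retained.

**Step 8**
Reactants: 11 (2S)-2-[(2S)-2,3-dihydro-1-benzofuran-2-yl]propan-1-ol
Product: 12 (2S)-2-[(2S)-5-bromo-2,3-dihydro-1-benzofuran-2-yl]propan-1-ol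
Conditions: NBS (1.05 equiv), MeCN, 0 °C → rt, dark
Reagents that add atoms: N-bromosuccinimide, O=C1CCC(=O)N1Br
Why: Electrophilic aromatic bromination; the ring oxygen directs to its para position C5, which is less hindered than the ortho position C7, and the primary alcohol is not oxidised under these non-aqueous, ionic conditions.

**Step 9**
Reactants: 12 (2S)-2-[(2S)-5-bromo-2,3-dihydro-1-benzofuran-2-yl]propan-1-ol; 13 tert-butyl acrylate
Product: 14 tert-butyl (2E)-3-{(2S)-2-[(2S)-1-hydroxypropan-2-yl]-2,3-dihydro-1-benzofuran-5-yl}prop-2-enoate
Conditions: 13 (2 equiv), Pd(OAc)2 (5 mol %), P(o-tol)3 (10 mol %), Et3N (3 equiv), DMF, 100 °C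
Reagents that add atoms: none
Why: Mizoroki–Heck reaction; zerovalent palladium formed in situ adds to the C5–Br bond, and syn insertion of the acrylate followed by syn β-hydride elimination gives the E alkene, with the free alcohol and the ring ether as spectators.

**Step 10**
Reactants: 14 tert-butyl (2E)-3-{(2S)-2-[(2S)-1-hydroxypropan-2-yl]-2,3-dihydro-1-benzofuran-5-yl}prop-2-enoate; 15 (2E)-3-(4-hydroxyphenyl)prop-2-enoic acid
Product: 16 (2S)-2-{(2S)-5-[(1E)-3-tert-butoxy-3-oxoprop-1-en-1-yl]-2,3-dihydro-1-benzofuran-2-yl}propyl (2E)-3-(4-hydroxyphenyl)prop-2-enoate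
Conditions: 15 (1.3 equiv), PPh3 (1.5 equiv), DIAD (1.5 equiv), THF, 0 °C → rt
Reagents that add atoms: none
Why: Mitsunobu esterification; the betaine deprotonates only the carboxylic acid (far more acidic than the phenol), whose carboxylate displaces the oxyphosphonium group at the primary carbon C2', so the phenol needs no protection; the ester oxygen on C2' comes from 15 and the hydroxyl oxygen of 14 leaves in Ph3PO, with no stereocentre involved.

**Step 11**
Reactants: 16 (2S)-2-{(2S)-5-[(1E)-3-tert-butoxy-3-oxoprop-1-en-1-yl]-2,3-dihydro-1-benzofuran-2-yl}propyl (2E)-3-(4-hydroxyphenyl)prop-2-enoate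
Product: 17 (2E)-3-[(2S)-2-{(2S)-1-{[(2E)-3-(4-hydroxyphenyl)prop-2-enoyl]oxy}propan-2-yl}-2,3-dihydro-1-benzofuran-5-yl]prop-2-enoic acid
Conditions: TFA/CH2Cl2 (1:4), 0 °C → rt
Reagents that add atoms: none
Why: Acidolysis of a tert-butyl ester by alkyl–oxygen cleavage with loss of 2-methylpropene; the primary coumarate ester, the aryl ether, both E alkenes and the two stereocentres are inert to anhydrous acid.

## Compound list

1 | 2-(2-bromophenyl)acetic acid | OC(=O)Cc1ccccc1Br | starting material
2 | 1-[(2-bromophenyl)acetyl]imidazole | O=C(Cc1ccccc1Br)n1ccnc1 | intermediate (not isolated)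
3 | 2-(2-bromophenyl)-N-methoxy-N-methylacetamide | CON(C)C(=O)Cc1ccccc1Br | intermediate
4 | isopropenylmagnesium bromide | C=C(C)[Mg]Br | starting material
5 | 1-(2-bromophenyl)-3-methylbut-3-en-2-one | C=C(C)C(=O)Cc1ccccc1Br | intermediate
6 | (2S)-1-(2-bromophenyl)-3-methylbut-3-en-2-ol | C=C(C)[C@@H](O)Cc1ccccc1Br | intermediate
7 | 1,1,3,3-tetramethyldisilazane | C[SiH](C)N[SiH](C)C | starting material
8 | {[(2S)-1-(2-bromophenyl)-3-methylbut-3-en-2-yl]oxy}dimethylsilane | C=C(C)[C@@H](O[SiH](C)C)Cc1ccccc1Br | intermediate
9 | (4R,5S)-5-[(2-bromophenyl)methyl]-2,2,4-trimethyl-1,2-oxasilolane | C[C@H]1C[Si](C)(C)O[C@H]1Cc1ccccc1Br | intermediate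
10 | (2S,3S)-4-(2-bromophenyl)-2-methylbutane-1,3-diol | C[C@@H](CO)[C@@H](O)Cc1ccccc1Br | intermediate
11 | (2S)-2-[(2S)-2,3-dihydro-1-benzofuran-2-yl]propan-1-ol | C[C@@H](CO)[C@@H]1Cc2ccccc2O1 | intermediate
12 | (2S)-2-[(2S)-5-bromo-2,3-dihydro-1-benzofuran-2-yl]propan-1-ol | C[C@@H](CO)[C@@H]1Cc2cc(Br)ccc2O1 | intermediate
13 | tert-butyl acrylate | C=CC(=O)OC(C)(C)C | starting material
14 | tert-butyl (2E)-3-{(2S)-2-[(2S)-1-hydroxypropan-2-yl]-2,3-dihydro-1-benzofuran-5-yl}prop-2-enoate | C[C@@H](CO)[C@@H]1Cc2cc(/C=C/C(=O)OC(C)(C)C)ccc2O1 | intermediate
15 | (2E)-3-(4-hydroxyphenyl)prop-2-enoic acid | OC(=O)/C=C/c1ccc(O)cc1 | starting material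
16 | (2S)-2-{(2S)-5-[(1E)-3-tert-butoxy-3-oxoprop-1-en-1-yl]-2,3-dihydro-1-benzofuran-2-yl}propyl (2E)-3-(4-hydroxyphenyl)prop-2-enoate | C[C@@H](COC(=O)/C=C/c1ccc(O)cc1)[C@@H]1Cc2cc(/C=C/C(=O)OC(C)(C)C)ccc2O1 | intermediate
17 | (2E)-3-[(2S)-2-{(2S)-1-{[(2E)-3-(4-hydroxyphenyl)prop-2-enoyl]oxy}propan-2-yl}-2,3-dihydro-1-benzofuran-5-yl]prop-2-enoic acid | C[C@@H](COC(=O)/C=C/c1ccc(O)cc1)[C@@H]1Cc2cc(/C=C/C(=O)O)ccc2O1 | target

## Step count and risk

Total: 11 steps. Longest linear sequence: 11 steps, from 1 to 17; compounds 4, 7, 13 and 15 are purchased.

**Step 5 (key step).**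
- **Risk.** Facial selectivity at C1' may be insufficient. The group that must differ from hydrogen on C2 is a primary CH2Ar, so the energy gap between the two reactive rotamers may be modest. Intermolecular hydrosilylation could also compete if the solution is too concentrated. Larger substituents on silicon are the first adjustment within the same reaction.
- **Fallback.** The fallback sets out from 6. Silylation with TBSCl and imidazole would give tert-butyl{[(2S)-1-(2-bromophenyl)-3-methylbut-3-en-2-yl]oxy}dimethylsilane F1. Hydroboration with catecholborane under RhCl(PPh3)3 catalysis is known to favour the syn isomer with silyl ethers of 2-substituted allylic alcohols, the opposite sense to uncatalysed dialkylborane addition. It would give 2-[(2S,3S)-4-(2-bromophenyl)-3-[(tert-butyldimethylsilyl)oxy]-2-methylbutyl]-1,3,2-benzodioxaborole F2. Oxidation in the same flask (NaOH, H2O2) would give (2S,3S)-4-(2-bromophenyl)-3-[(tert-butyldimethylsilyl)oxy]-2-methylbutan-1-ol F3. TBAF would then release diol 10, where the route is rejoined.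

**Step 3.**
- **Risk.** Enantioface discrimination may be incomplete, because the isopropenyl and 2-bromobenzyl groups do not differ greatly in bulk. Some conjugate reduction or hydroboration of the alkene is also possible.

**Step 7.**
- **Risk.** The primary hydroxyl may compete, either by slow seven-membered closure or by intermolecular arylation. Hydrodebromination of the arene at 110 °C is also possible.
- **Fallback.** The fallback sets out from 10. Selective silylation of the primary hydroxyl (TBSCl, imidazole, CH2Cl2, 0 °C) would give (2S,3S)-1-(2-bromophenyl)-4-[(tert-butyldimethylsilyl)oxy]-3-methylbutan-2-ol F4. The copper-catalysed closure, now with a single nucleophile, would give tert-butyl{(2S)-2-[(2S)-2,3-dihydro-1-benzofuran-2-yl]propoxy}dimethylsilane F5. TBAF would return alcohol 11.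

**Step 10.**
- **Risk.** Chemoselectivity may be lost through alkylation of the phenol oxygen by the oxyphosphonium intermediate or through oligomer formation from 15. Separation from Ph3PO may be tedious.
- **Fallback.** The fallback sets out from 14. Carbodiimide acylation (EDC·HCl, DMAP, CH2Cl2) with commercial (E)-4-acetoxycinnamic acid would give (2S)-2-{(2S)-5-[(1E)-3-tert-butoxy-3-oxoprop-1-en-1-yl]-2,3-dihydro-1-benzofuran-2-yl}propyl (2E)-3-(4-acetoxyphenyl)prop-2-enoate F6. Selective removal of the aryl acetate with hydrazine acetate in DMF, which leaves the alkyl esters alone, would return to 16.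

## Further compounds

F1 | step 5 | tert-butyl{[(2S)-1-(2-bromophenyl)-3-methylbut-3-en-2-yl]oxy}dimethylsilane | C=C(C)[C@@H](O[Si](C)(C)C(C)(C)C)Cc1ccccc1Br
F2 | step 5 | 2-[(2S,3S)-4-(2-bromophenyl)-3-[(tert-butyldimethylsilyl)oxy]-2-methylbutyl]-1,3,2-benzodioxaborole | C[C@@H](CB1Oc2ccccc2O1)[C@@H](O[Si](C)(C)C(C)(C)C)Cc1ccccc1Br
F3 | step 5 | (2S,3S)-4-(2-bromophenyl)-3-[(tert-butyldimethylsilyl)oxy]-2-methylbutan-1-ol | C[C@@H](CO)[C@@H](O[Si](C)(C)C(C)(C)C)Cc1ccccc1Br
F4 | step 7 | (2S,3S)-1-(2-bromophenyl)-4-[(tert-butyldimethylsilyl)oxy]-3-methylbutan-2-ol | C[C@@H](CO[Si](C)(C)C(C)(C)C)[C@@H](O)Cc1ccccc1Br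
F5 | step 7 | tert-butyl{(2S)-2-[(2S)-2,3-dihydro-1-benzofuran-2-yl]propoxy}dimethylsilane | C[C@@H](CO[Si](C)(C)C(C)(C)C)[C@@H]1Cc2ccccc2O1
F6 | step 10 | (2S)-2-{(2S)-5-[(1E)-3-tert-butoxy-3-oxoprop-1-en-1-yl]-2,3-dihydro-1-benzofuran-2-yl}propyl (2E)-3-(4-acetoxyphenyl)prop-2-enoate | C[C@@H](COC(=O)/C=C/c1ccc(OC(C)=O)cc1)[C@@H]1Cc2cc(/C=C/C(=O)OC(C)(C)C)ccc2O1
A1 | alternative 1 | (S)-tert-butyldimethyl[2-(4,4,5,5-tetramethyl-1,3,2-dioxaborolan-2-yl)propoxy]silane | C[C@@H](CO[Si](C)(C)C(C)(C)C)B1OC(C)(C)C(C)(C)O1
A2 | alternative 1 | vinyllithium | [Li]C=C
A3 | alternative 1 | 2-chlorophenyl trifluoromethanesulfonate | O=S(=O)(Oc1ccccc1Cl)C(F)(F)F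
A4 | alternative 1 | tert-butyl{[(2R,3S)-4-(2-chlorophenyl)-2-methyl-3-(4,4,5,5-tetramethyl-1,3,2-dioxaborolan-2-yl)butyl]oxy}dimethylsilane | C[C@@H](CO[Si](C)(C)C(C)(C)C)[C@@H](B1OC(C)(C)C(C)(C)O1)Cc1ccccc1Cl
A5 | alternative 2 | 2,2,2-trichloroethyl 2-{5-bromo-2-[(2R)-3-[(tert-butyldimethylsilyl)oxy]-2-methylpropoxy]phenyl}-2-diazoacetate | C[C@@H](CO[Si](C)(C)C(C)(C)C)COc1ccc(Br)cc1C(=[N+]=[N-])C(=O)OCC(Cl)(Cl)Cl
A6 | alternative 2 | 2,2,2-trichloroethyl (2R,3R)-5-bromo-2-{(2S)-1-[(tert-butyldimethylsilyl)oxy]propan-2-yl}-2,3-dihydro-1-benzofuran-3-carboxylate (cis) | C[C@@H](CO[Si](C)(C)C(C)(C)C)[C@@H]1[C@H](C(=O)OCC(Cl)(Cl)Cl)c2cc(Br)ccc2O1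
A7 | alternative 3 | 4-bromo-2-iodophenol | Oc1ccc(Br)cc1I
A8 | alternative 3 | isoprene (2-methylbuta-1,3-diene) | C=CC(C)=C
A9 | alternative 3 | (2S)-5-bromo-2-(prop-1-en-2-yl)-2,3-dihydro-1-benzofuran | C=C(C)[C@@H]1Cc2cc(Br)ccc2O1
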